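**A leftover.** The summer flask still shows 13.7% of its electrophile at 10.0 h, after 13.9% at 8.00 h, while the winter run is down to 0.3% by 8.00 h. You want to know what holds the summer flask back, and what to do about it.

| setting | summer | winter | flask |
|---|---|---|---|
| electrophile | 0.057 M | 0.038 M | 0.057 M |
| nucleophile | 0.0513 M | 0.0513 M | 0.0513 M |
| free base | 0.0456 M | 0.0456 M | 0.0456 M |
| remark | the very flask that is asked about, followed so far | run made earlier |  |
| time |  |  | 12 h |

- summer (time / h: target / %, electrophile / %): 0.667: 26.6, 43.7; 2.00: 24.7, 26.0; 3.00: 25.3, 20.6; 5.00: 25.1, 16.1; 8.00: 26.0, 13.9; 10.0: 25.9, 13.7
- winter (time / h: target / %, electrophile / %): 0.667: 34.2, 30.0; 1.00: 31.2, 22.6; 2.00: 29.1, 9.4; 3.00: 29.3, 3.3; 5.00: 29.3, 1.1; 8.00: 30.1, 0.3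

(standard deviation of a reading: 0.5 percentage points)

- epsilon: change nothing and wait 4.0 h more
- theta: at 12 h take out 90% of the target then present, then wait 4.0 h
- delta: at 12 h add nucleophile, 100% of the amount charged, then wait 4.0 h
- eta: at 12 h add free base, 100% of the amount charged, then wait 4.0 h
- zeta: at 12 h add electrophile, 50.0% of the amount charged, then wait 4.0 h

- target that was removed still counts
- the analysis behind the earlier runs scatters by 0.5 percentage points, standard deviation
- candidate steps: electrophile + nucleophile -> acid set free + target; acid set free + free base <-> salt of the base; nucleophile + acid set free <-> protonated nucleophile; target <-> isomer of the product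
- additions bring no volume worth counting

- target, in percent of the electrophile first charged, at 12 h
- the option that brings most further target ("none" if no option brings more than 2 percentage points) (epsilon / theta / delta / eta / zeta / none)
- target present, with what was taken out counted in, in percent of the electrophile first charged, after eta
- target present, with what was taken out counted in, in percent of the electrophile first charged, after zeta

**One number.** Each electrophile that reacts consumes one nucleophile and frees one acid. Let E, N and B be the charges of electrophile, nucleophile and free base. The free base binds acid up to B; beyond that, count strictly and let each further acid protonate one nucleophile, and the reacted amount at that point is the mean of N and B, or N if that is less. Protonation stands among the candidate steps as reversible, so this amount marks where the reaction slows, not where it ends. The summer flask has 0.850 as its slowing fraction β, the lesser of those two amounts divided by E: the share of the electrophile reacted when, counted so, the nucleophile, the limiting reagent, is consumed or protonated. The winter run has 1.28, above one, so its electrophile can go.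

**Reading it.** The summer flask should slow down with about 15.0% of its electrophile left. The last reading lies 1.3 percentage points below that, more than the scatter, so the summer flask goes on past the mark, and one number gives where it slows, not a final level. The late winter reading gives a target share s of the reacted electrophile of 0.302, so my reckoning for the summer flask at 12 h is s times β, 25.7%. Taking out 90% of the target leaves β alone, but s refills it from the isomer, for a total of 41.8%. Delta lifts β above one, for a gain of 4.5 points, so I choose theta.

**The forecast.** It says the summer flask “stalls near 86% conversion” and gives 26%, choosing theta, with 26.9% after eta and 26.4% after zeta. β stands beside this with one division and one product.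

**The mechanism.**

    electrophile + nucleophile → acid set free + target (k = 1.80 L mol⁻¹ min⁻¹)
    acid set free + free base ⇌ salt of the base (K = 1.40 × 10⁵ L mol⁻¹, k = 18.0 L mol⁻¹ min⁻¹)
    nucleophile + acid set free ⇌ protonated nucleophile, settled at all times (K = 3300 L mol⁻¹)
    target ⇌ isomer of the product (K = 2.40, k = 0.0360 min⁻¹)

**What came.** The summer flask gives 25.8% of target at 12 h, and theta is best, gaining 17 points against 3.7 points for delta; eta ends at 26.4%, zeta at 26.3%. Target and isomer relax with a half-life of 0.227 h, far shorter than 12 h, and the summer flask then holds 25.8% of target beside 61.7% of isomer, with 12.6% of electrophile against the 15.0% from β. A neighbour charged with 0.013 M of nucleophile has β of 0.228, so s times β is 6.89%, and that flask holds 6.71% of target.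

The data were computed with made-up constants, and the scatter is random.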